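**Plan**
1. Retrosynthesis: the chalcone Cα=Cβ bond (Claisen–Schmidt) and the C1'–acetyl bond are cut first, which leaves a 2-alkyl-5-methoxyresorcinol.
2. Ring A is then cut at C1'–C2' and C4'–C5'. C2'(OH)–C3'(side chain)–C4'(OH) is a 2-substituted malonyl unit and C1'–C6'(OMe)–C5' is the carbon skeleton of 2-methoxypropene. The ring has a local twofold axis through C3' and C6', so later acetylation at C1' or C5' gives the same compound.
3. The malonyl piece is cut at the C1=C2 styrene bond (cross-metathesis) and at the C3–malonate bond (iridium allylic alkylation of a 7-arylhept-2-enyl carbonate).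
4. Forward order: arylpentanoic acid → allyl carbonate → C3 stereocentre → (E)-styrene → malonyl dichloride → ring A by [3+3] double C-acylation → acetyl group → chalcone, with loss of the aryl esters in the last step.
5. Stereochemistry: the only stereocentre, C3 (R), comes from the chiral Ir–phosphoramidite catalyst and is not enolisable in any later intermediate; both alkenes are E under thermodynamic control.

Key step: step 11

Assumption: the (Sa,S,S)-enantiomer of the phosphoramidite is taken to give the (R)-branched malonate in step 7, following the facial rule of this catalyst family for (E)-alkyl allyl carbonates; if the antipode forms, the (Ra,R,R)-ligand is used instead.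

**Step 1**
Reactants: 1 5-(4-hydroxyphenyl)pentanoic acid
Product: 2 4-(5-hydroxypentyl)phenol
Conditions: BH3·THF (3 equiv), THF, 0 °C → rt; MeOH quench
Reagents that add atoms: none
Why: Borane reduction of a carboxylic acid proceeds through the acyloxyborane to the primary alcohol; the phenol only consumes hydride and is set free again on methanolysis.

**Step 2**
Reactants: 2 4-(5-hydroxypentyl)phenol
Product: 3 4-(5-hydroxypentyl)phenyl pivalate
Conditions: PivCl (1.05 equiv), 1 M aq NaOH (1.2 equiv), Bu4NHSO4 (5 mol%), CH2Cl2, 0 °C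
Reagents that add atoms: pivaloyl chloride, CC(C)(C)C(=O)Cl
Why: Under Schotten–Baumann phase-transfer conditions only the phenoxide is formed and acylated, so this chemoselective O-acylation should leave the aliphatic alcohol free.

**Step 3**
Reactants: 3 4-(5-hydroxypentyl)phenyl pivalate
Product: 4 4-(5-oxopentyl)phenyl pivalate
Conditions: TEMPO (10 mol%), PhI(OAc)2 (1.1 equiv), CH2Cl2, rt
Reagents that add atoms: none
Why: The TEMPO/PhI(OAc)2 (oxoammonium) oxidation takes a primary alcohol to the aldehyde without over-oxidation and does not touch the aryl ester.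

**Step 4**
Reactants: 4 4-(5-oxopentyl)phenyl pivalate; 5 (triphenylphosphoranylidene)acetaldehyde
Product: 6 4-[(5E)-7-oxohept-5-en-1-yl]phenyl pivalate
Conditions: 5 (1.15 equiv), toluene, 80 °C
Reagents that add atoms: none
Why: Wittig olefination with the stabilised formyl ylide should give the (E)-enal, the limited excess of ylide holding back a second homologation.

**Step 5**
Reactants: 6 4-[(5E)-7-oxohept-5-en-1-yl]phenyl pivalate
Product: 7 4-[(5E)-7-hydroxyhept-5-en-1-yl]phenyl pivalate
Conditions: NaBH4, CeCl3·7H2O, MeOH, −20 °C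
Reagents that add atoms: none
Why: Luche reduction delivers hydride 1,2 to the enal and should give the (E)-allylic alcohol, the hindered aryl pivalate being inert at this temperature.

**Step 6**
Reactants: 7 4-[(5E)-7-hydroxyhept-5-en-1-yl]phenyl pivalate
Product: 8 4-[(5E)-7-(methoxycarbonyloxy)hept-5-en-1-yl]phenyl pivalate
Conditions: ClCO2Me, pyridine, CH2Cl2, 0 °C
Reagents that add atoms: methyl chloroformate, COC(=O)Cl
Why: Carbonate formation by acylation of the primary allylic alcohol installs the leaving group that the iridium catalyst requires.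

**Step 7**
Reactants: 8 4-[(5E)-7-(methoxycarbonyloxy)hept-5-en-1-yl]phenyl pivalate; 9 di-tert-butyl malonate
Product: 10 di-tert-butyl 2-[(3R)-7-(4-pivaloyloxyphenyl)hept-1-en-3-yl]malonate
Conditions: [Ir(cod)Cl]2 (2 mol%), (Sa,S,S)-Feringa-type phosphoramidite (4 mol%), TBD (8 mol%), THF, rt (activation); then 8, 9 (1.5 equiv), 50 °C
Reagents that add atoms: none
Why: Iridium-catalysed asymmetric allylic alkylation in its salt-free form: the cyclometalated Ir–phosphoramidite ionises the carbonate, the methoxide set free deprotonates the malonate, and attack at the substituted allyl terminus gives the branched product, with the chiral ligand selecting the face of the (E)-allyl unit that sets C3 as (R).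

**Step 8**
Reactants: 10 di-tert-butyl 2-[(3R)-7-(4-pivaloyloxyphenyl)hept-1-en-3-yl]malonate; 11 4-vinylphenyl acetate
Product: 12 di-tert-butyl 2-[(1E,3R)-1-(4-acetoxyphenyl)-7-(4-pivaloyloxyphenyl)hept-1-en-3-yl]malonate
Conditions: Hoveyda–Grubbs II (5 mol%), 11 (4 equiv), CH2Cl2, 40 °C
Reagents that add atoms: none
Why: Olefin cross-metathesis of the hindered terminal alkene with an excess of the reactive styrene should give the thermodynamically preferred (E)-styrene without involving the allylic stereocentre.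

**Step 9**
Reactants: 12 di-tert-butyl 2-[(1E,3R)-1-(4-acetoxyphenyl)-7-(4-pivaloyloxyphenyl)hept-1-en-3-yl]malonate
Product: 13 2-[(1E,3R)-1-(4-acetoxyphenyl)-7-(4-pivaloyloxyphenyl)hept-1-en-3-yl]malonic acid
Conditions: TFA/CH2Cl2 (1:3), 0 °C → rt
Reagents that add atoms: none
Why: Acidolysis of the tert-butyl esters (E1 loss of isobutene) should free the malonic acid below the temperature of decarboxylation, the aryl esters being stable to TFA and the ester-deactivated styrene slow to protonate.

**Step 10**
Reactants: 13 2-[(1E,3R)-1-(4-acetoxyphenyl)-7-(4-pivaloyloxyphenyl)hept-1-en-3-yl]malonic acid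
Product: 14 2-[(1E,3R)-1-(4-acetoxyphenyl)-7-(4-pivaloyloxyphenyl)hept-1-en-3-yl]malonyl dichloride
Conditions: (COCl)2 (3 equiv), DMF (cat.), CH2Cl2, 0 °C → rt; evaporate, use crude
Reagents that add atoms: oxalyl chloride, O=C(Cl)C(=O)Cl
Why: Vilsmeier-catalysed acid chloride formation converts both carboxyl groups and gives only gaseous co-products, so the dichloride can be used without purification.

**Step 11**
Reactants: 14 2-[(1E,3R)-1-(4-acetoxyphenyl)-7-(4-pivaloyloxyphenyl)hept-1-en-3-yl]malonyl dichloride; 15 2-methoxypropene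
Product: 18 4-[(1E,3R)-3-(2,6-dihydroxy-4-methoxyphenyl)-7-(4-pivaloyloxyphenyl)hept-1-en-1-yl]phenyl acetate, via keto acid chloride 16 (not isolated), via cyclohexenedione 17 (not isolated)
Conditions: 15 (3 equiv), Et2O/CH2Cl2, −30 °C → rt; aqueous work-up at pH 5–6
Reagents that add atoms: none
Why: The nucleophilic CH2 of 15 attacks one acyl chloride of 14 (or the chlorocarbonyl ketene formed from it by loss of HCl), and the oxocarbenium ion loses a proton from its methyl group to regenerate an enol ether in 16. The terminal carbon of this 2-methoxyallyl unit is then acylated by the second acyl group in a 6-(enolendo)-exo-trig closure (equivalently a 6π-electrocyclisation of the dienyl ketene) to give 17, which enolises to the arene with the methyl ether kept para to the side chain. The closest known reaction is the Effenberger cyclisation, the α,α'-diacylation of ketone enol ethers with malonyl dichlorides that gives phloroglucinol monoalkyl ethers and bicyclo[3.3.1]nonanetriones. No stereocentre is formed, and C3 is β to both acyl groups, so it cannot enolise and is carried through unchanged. The step needs closure through carbon and not through the ether oxygen (which would give a 4-hydroxy-2-pyranone with loss of MeCl); low temperature and excess enol ether favour kinetic deprotonation at the methyl group, which leaves a carbon nucleophile, and the C2 substituent favours both the ketene pathway and the folded conformer. The two acyl chlorides are identical, so there is no regiochemical question, and the electron-withdrawing aryl esters should keep the styrene and C3 from ionising in the HCl that the excess enol ether takes up.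

**Step 12**
Reactants: 18 4-[(1E,3R)-3-(2,6-dihydroxy-4-methoxyphenyl)-7-(4-pivaloyloxyphenyl)hept-1-en-1-yl]phenyl acetate
Product: 20 4-[(1E,3R)-3-(3-acetyl-2,6-dihydroxy-4-methoxyphenyl)-7-(4-pivaloyloxyphenyl)hept-1-en-1-yl]phenyl acetate, via difluoroboron chelate 19 (not isolated)
Conditions: Ac2O (1.2 equiv), BF3·OEt2 (3 equiv), CH2Cl2, −10 → 0 °C; then aq NaOAc, MeOH, rt
Reagents that add atoms: acetic anhydride, CC(=O)OC(C)=O
Why: Friedel–Crafts C-acetylation of the phloroglucinol-type ring: the two free positions are equivalent, the first acyl group deactivates the ring against a second, and the product is held as its BF2 chelate until hydrolysis on work-up.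

**Step 13**
Reactants: 20 4-[(1E,3R)-3-(3-acetyl-2,6-dihydroxy-4-methoxyphenyl)-7-(4-pivaloyloxyphenyl)hept-1-en-1-yl]phenyl acetate; 21 4-hydroxybenzaldehyde
Product: 22 (E)-1-{2,4-dihydroxy-3-[(1E,3R)-1,7-bis(4-hydroxyphenyl)hept-1-en-3-yl]-6-methoxyphenyl}-3-(4-hydroxyphenyl)prop-2-en-1-one
Conditions: 21 (3 equiv), 50% aq KOH, EtOH, rt, Ar; then 1 M HCl to pH 4, 0 °C
Reagents that add atoms: none
Why: Claisen–Schmidt condensation (crossed aldol, E1cB dehydration) should give the (E)-enone, and the same hydroxide saponifies the aryl acetate and pivalate, so the free target is obtained in one operation.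

**Compound list**
1 | 5-(4-hydroxyphenyl)pentanoic acid | O=C(O)CCCCc1ccc(O)cc1 | starting material
2 | 4-(5-hydroxypentyl)phenol | OCCCCCc1ccc(O)cc1 | intermediate
3 | 4-(5-hydroxypentyl)phenyl pivalate | CC(C)(C)C(=O)Oc1ccc(CCCCCO)cc1 | intermediate
4 | 4-(5-oxopentyl)phenyl pivalate | CC(C)(C)C(=O)Oc1ccc(CCCCC=O)cc1 | intermediate
5 | (triphenylphosphoranylidene)acetaldehyde | O=CC=P(c1ccccc1)(c1ccccc1)c1ccccc1 | starting material
6 | 4-[(5E)-7-oxohept-5-en-1-yl]phenyl pivalate | CC(C)(C)C(=O)Oc1ccc(CCCC/C=C/C=O)cc1 | intermediate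
7 | 4-[(5E)-7-hydroxyhept-5-en-1-yl]phenyl pivalate | CC(C)(C)C(=O)Oc1ccc(CCCC/C=C/CO)cc1 | intermediate
8 | 4-[(5E)-7-(methoxycarbonyloxy)hept-5-en-1-yl]phenyl pivalate | COC(=O)OC/C=C/CCCCc1ccc(OC(=O)C(C)(C)C)cc1 | intermediate
9 | di-tert-butyl malonate | CC(C)(C)OC(=O)CC(=O)OC(C)(C)C | starting material
10 | di-tert-butyl 2-[(3R)-7-(4-pivaloyloxyphenyl)hept-1-en-3-yl]malonate | CC(C)(C)OC(=O)C(C(=O)OC(C)(C)C)[C@@H](C=C)CCCCc1ccc(OC(=O)C(C)(C)C)cc1 | intermediate
11 | 4-vinylphenyl acetate (4-acetoxystyrene) | CC(=O)Oc1ccc(C=C)cc1 | starting material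
12 | di-tert-butyl 2-[(1E,3R)-1-(4-acetoxyphenyl)-7-(4-pivaloyloxyphenyl)hept-1-en-3-yl]malonate | CC(C)(C)OC(=O)C(C(=O)OC(C)(C)C)[C@@H](/C=C/c1ccc(OC(C)=O)cc1)CCCCc1ccc(OC(=O)C(C)(C)C)cc1 | intermediate
13 | 2-[(1E,3R)-1-(4-acetoxyphenyl)-7-(4-pivaloyloxyphenyl)hept-1-en-3-yl]malonic acid | OC(=O)C(C(=O)O)[C@@H](/C=C/c1ccc(OC(C)=O)cc1)CCCCc1ccc(OC(=O)C(C)(C)C)cc1 | intermediate
14 | 2-[(1E,3R)-1-(4-acetoxyphenyl)-7-(4-pivaloyloxyphenyl)hept-1-en-3-yl]malonyl dichloride | O=C(Cl)C(C(=O)Cl)[C@@H](/C=C/c1ccc(OC(C)=O)cc1)CCCCc1ccc(OC(=O)C(C)(C)C)cc1 | intermediate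
15 | 2-methoxypropene | COC(C)=C | starting material
16 | 2-[(1E,3R)-1-(4-acetoxyphenyl)-7-(4-pivaloyloxyphenyl)hept-1-en-3-yl]-5-methoxy-3-oxohex-5-enoyl chloride (C2 epimers) | C=C(OC)CC(=O)C(C(=O)Cl)[C@@H](/C=C/c1ccc(OC(C)=O)cc1)CCCCc1ccc(OC(=O)C(C)(C)C)cc1 | intermediate (not isolated)
17 | 2-[(1E,3R)-1-(4-acetoxyphenyl)-7-(4-pivaloyloxyphenyl)hept-1-en-3-yl]-5-methoxycyclohex-4-ene-1,3-dione (keto tautomer of 18) | COC1=CC(=O)C([C@@H](/C=C/c2ccc(OC(C)=O)cc2)CCCCc2ccc(OC(=O)C(C)(C)C)cc2)C(=O)C1 | intermediate (not isolated)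
18 | 4-[(1E,3R)-3-(2,6-dihydroxy-4-methoxyphenyl)-7-(4-pivaloyloxyphenyl)hept-1-en-1-yl]phenyl acetate | COc1cc(O)c([C@@H](/C=C/c2ccc(OC(C)=O)cc2)CCCCc2ccc(OC(=O)C(C)(C)C)cc2)c(O)c1 | intermediate
19 | difluoroboron chelate of 20 (O–BF2–O bridge between the acetyl oxygen and the adjacent phenol oxygen) | COc1cc(O)c([C@@H](/C=C/c2ccc(OC(C)=O)cc2)CCCCc2ccc(OC(=O)C(C)(C)C)cc2)c2O[B-](F)(F)[O+]=C(C)c12 | intermediate (not isolated)
20 | 4-[(1E,3R)-3-(3-acetyl-2,6-dihydroxy-4-methoxyphenyl)-7-(4-pivaloyloxyphenyl)hept-1-en-1-yl]phenyl acetate | COc1cc(O)c([C@@H](/C=C/c2ccc(OC(C)=O)cc2)CCCCc2ccc(OC(=O)C(C)(C)C)cc2)c(O)c1C(C)=O | intermediate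
21 | 4-hydroxybenzaldehyde | O=Cc1ccc(O)cc1 | starting material
22 | (E)-1-{2,4-dihydroxy-3-[(1E,3R)-1,7-bis(4-hydroxyphenyl)hept-1-en-3-yl]-6-methoxyphenyl}-3-(4-hydroxyphenyl)prop-2-en-1-one | COc1cc(O)c([C@@H](/C=C/c2ccc(O)cc2)CCCCc2ccc(O)cc2)c(O)c1C(=O)/C=C/c1ccc(O)cc1 | target

**Step count and risks**
Total step count: 13. Longest linear sequence: 13 steps (1 → 22); compounds 5, 9, 11, 15 and 21 are bought.

Most likely to fail, in this order:

1. Step 11. What may go wrong: ring closure through the enol-ether oxygen with loss of the methyl group, or self-condensation of the acyl ketene, may outrun the second C-acylation; the HCl formed may also ionise the C3 position. Fallback: ring A would be built by a Claisen–Dieckmann [4+2] sequence that forms C1'–C2' and C3'–C4' instead. It sets out from diacid 13. Thermal decarboxylation (pyridine, 100 °C) should give (3S,4E)-5-(4-acetoxyphenyl)-3-{4-[4-(pivaloyloxy)phenyl]butyl}pent-4-enoic acid F1 (same spatial arrangement, the descriptor changes with the CIP ranking). Oxalyl chloride converts it into the acid chloride F2. F2 is added at −78 °C to the lithium dienolate of methyl (E)-3-methoxybut-2-enoate (LDA, THF), whose γ-carbon is acylated to give the δ-keto-β-methoxy enoate F3, which already carries the methyl ether on the future C6'. Base (DBU, toluene, 80 °C) should then effect Dieckmann condensation of the ketone α-carbon next to C3 onto the ester, and the resulting dione enolises to resorcinol 18, where the route is rejoined.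

2. Step 12. What may go wrong: acid-promoted ipso-protonation of the very electron-rich ring may cleave or racemise the C3–aryl bond (retro-Friedel–Crafts), and O-acylation may compete with C-acylation. Fallback: the acetyl group would be introduced without a Lewis acid, setting out from 18. Mono-iodination at one of the two equivalent ring positions (I2, NaHCO3, THF/H2O, 0 °C) should give the iodoresorcinol F4. Stille coupling with tributyl(1-ethoxyvinyl)stannane (Pd(PPh3)4, toluene, 90 °C) gives the aryl enol ether F5. Brief hydrolysis with dilute aqueous HCl in THF at 0 °C releases the methyl ketone and returns to the route at 20.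

3. Step 13. What may go wrong: enolate formation and aldol addition may be sluggish because both partners are deactivated as phenolates, and the 2'-hydroxychalcone may cyclise to the flavanone on acidification. Fallback: the condensation would be run on protected partners, setting out from 20. O-Allylation of the non-chelated ring-A hydroxyl (allyl bromide, K2CO3, acetone, rt) should give the allyl ether F6. Condensation with 4-(allyloxy)benzaldehyde (KOH, EtOH/H2O, rt) then involves only remote phenolates (those set free by ester hydrolysis) and gives the bis-allyl chalcone F7. Pd(PPh3)4 with morpholine (THF, rt) removes both allyl groups and arrives at 22.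

**Further compounds**
F1 | step 11 | (3S,4E)-5-(4-acetoxyphenyl)-3-{4-[4-(pivaloyloxy)phenyl]butyl}pent-4-enoic acid | O=C(O)C[C@@H](/C=C/c1ccc(OC(C)=O)cc1)CCCCc1ccc(OC(=O)C(C)(C)C)cc1
F2 | step 11 | (3S,4E)-5-(4-acetoxyphenyl)-3-{4-[4-(pivaloyloxy)phenyl]butyl}pent-4-enoyl chloride | O=C(Cl)C[C@@H](/C=C/c1ccc(OC(C)=O)cc1)CCCCc1ccc(OC(=O)C(C)(C)C)cc1
F3 | step 11 | methyl (2E,7S,8E)-9-(4-acetoxyphenyl)-3-methoxy-5-oxo-7-{4-[4-(pivaloyloxy)phenyl]butyl}nona-2,8-dienoate | COC(=O)/C=C(/OC)CC(=O)C[C@@H](/C=C/c1ccc(OC(C)=O)cc1)CCCCc1ccc(OC(=O)C(C)(C)C)cc1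
F4 | step 12 | 4-[(1E,3R)-3-(2,6-dihydroxy-3-iodo-4-methoxyphenyl)-7-(4-pivaloyloxyphenyl)hept-1-en-1-yl]phenyl acetate | COc1cc(O)c([C@@H](/C=C/c2ccc(OC(C)=O)cc2)CCCCc2ccc(OC(=O)C(C)(C)C)cc2)c(O)c1I
F5 | step 12 | 4-[(1E,3R)-3-[3-(1-ethoxyvinyl)-2,6-dihydroxy-4-methoxyphenyl]-7-(4-pivaloyloxyphenyl)hept-1-en-1-yl]phenyl acetate | COc1cc(O)c([C@@H](/C=C/c2ccc(OC(C)=O)cc2)CCCCc2ccc(OC(=O)C(C)(C)C)cc2)c(O)c1C(=C)OCC
F6 | step 13 | 4-[(1E,3R)-3-(3-acetyl-6-allyloxy-2-hydroxy-4-methoxyphenyl)-7-(4-pivaloyloxyphenyl)hept-1-en-1-yl]phenyl acetate | COc1cc(OCC=C)c([C@@H](/C=C/c2ccc(OC(C)=O)cc2)CCCCc2ccc(OC(=O)C(C)(C)C)cc2)c(O)c1C(C)=O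
F7 | step 13 | (E)-1-{4-allyloxy-3-[(1E,3R)-1,7-bis(4-hydroxyphenyl)hept-1-en-3-yl]-2-hydroxy-6-methoxyphenyl}-3-(4-allyloxyphenyl)prop-2-en-1-one | COc1cc(OCC=C)c([C@@H](/C=C/c2ccc(O)cc2)CCCCc2ccc(O)cc2)c(O)c1C(=O)/C=C/c1ccc(OCC=C)cc1
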